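The target in the asked flask, followed so far as the autumn run, is flat from its first reading, while the solid substrate reads 0.7% at 20.0 min, within the scatter of 1 percentage point around zero.

| flask | solid substrate | second substrate | gas | temperature | remark | time |
|---|---|---|---|---|---|---|
| autumn | 0.10 M | 0.20 equiv | 58 mM (held) | 25 °C | the very flask that is asked about, followed so far |  |
| winter | 0.10 M | 0.10 equiv | 58 mM (held) | 10 °C | run made earlier |  |
| flask | 0.10 M | 0.200 equiv | 58 mM (held) | 25 °C |  | 20 min |

- autumn (time / min: target / %, solid substrate / %): 3.00: 25.5, 1.1; 6.00: 25.9, 0; 8.00: 25.8, 1.1; 12.0: 24.4, 0; 15.0: 24.9, 2.7; 20.0: 26.0, 0.7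
- winter (time / min: target / %, solid substrate / %): 2.00: 15.3, 1.0; 3.00: 21.4, 0.7; 4.00: 26.5, 0; 6.00: 35.9, 0; 8.00: 40.8, 0.2; 12.0: 47.9, 0.1; 20.0: 50.5, 1.8

(readings scatter by 1 percentage point)

- given per volume of solution although it is solid: solid substrate
- at the start none of reagent is dissolved
- removed target is counted in
- the numbers in the tables scatter with a standard deviation of 1 percentage point
- reactions considered so far: solid substrate <-> starting material; second substrate + reagent <-> second product; second substrate <-> dormant form; gas <-> reagent; starting material + reagent <-> target
- at the start none of the solid substrate is in solution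

- larch: at 20 min raise the temperature by 25 K, then wait 10 min
- oak: change nothing and wait 10 min more
- alder: at 20 min take out 90% of the target then present, then wait 10 min

- target, in percent of the solid substrate first charged, at 20 min
- the remedy with the largest gain of target, or "none" below 2 percentage points (larch / oak / alder / none)
- target present, with what was taken out counted in, in percent of the solid substrate first charged, after oak
- target present, with what was taken out counted in, in percent of the solid substrate first charged, after alder

The autumn target readings average 25.4%. This is the standing share, the fraction of the dissolved pool, starting material plus target, that stands as target while gas is held. With gas held, the step reads as a reversible, pseudo-first-order relaxation, so my reckoning puts the asked flask at 25.4% now and after oak. The winter run climbs to 50.5%, twice that share, so larch should lower the target, although that run changes temperature and second substrate together.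

Alder needs a bracket. It removes 22.9% of the charge and leaves a pool of 77.1%. From below, a stalled pool re-forms nothing, and the total stays at 25.4%. From above, the pool refills from below to the standing share of itself, for a total of 42.5%. The half-life tightens this: 3 halvings by 3.00 min leave a gap of 3.17%, more than the readings show, so the half-life is under 1.00 min. If the flat is a relaxation, 10 min is then more than 10.0 half-lives, leaving under 0.0977% of the gap. My reckoning therefore stands at the upper bound, with a stall as the remaining doubt.

The forecast, holding that “the plateau is an equilibrium”, gives 25.4% now, 25.4% after oak and 42.5% after alder (36% to 45%), and chooses alder, its point lying on the upper bound and its high end above it.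

The flask gives 25.5% now, 25.5% after oak and 42.6% after alder; larch brings −20 points, alder 17 points, and the choice is alder.

    solid substrate ⇌ starting material, rate k1*(cs1 - [starting material]) while solid is left; crystals form when [starting material] > cs1 (solubility = 0.0880 M, k = 0.164 s⁻¹)
    second substrate + reagent ⇌ second product (K = 87.7 M⁻¹, k = 2.31 M⁻¹ s⁻¹, Ea = 41.0 kJ mol⁻¹, ΔH = −27.0 kJ mol⁻¹)
    second substrate ⇌ dormant form (K = 19.8, k = 0.00963 s⁻¹, Ea = 78.0 kJ mol⁻¹, ΔH = −44.0 kJ mol⁻¹)
    gas ⇌ reagent, rate k4*(csat - [reagent]) (kL = 1.98 s⁻¹)
    starting material + reagent ⇌ target (K = 5.90 M⁻¹, k = 0.131 M⁻¹ s⁻¹, Ea = 68.0 kJ mol⁻¹, ΔH = −53.0 kJ mol⁻¹)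
    (constants at 25 °C)

The falling back of target to starting material and reagent is the main reason for the flat: the run without it ends at >99.9%, against 25.5%. After alder, the pool in the asked flask refills to the standing share of itself, 19.6% of the charge. The neighbour flask with 0.17 M of solid substrate still holds 30.5% as solid at 20.0 min, and its dissolved pool is 69.5%. The standing share of that pool is 17.7%, and that flask holds 17.7% of target.

All runs were computed for substances that don't exist.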